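**Retrosynthetic overview**
- Feature: in this (2S)-flavanone, ring C is joined to ring A through the adjacent atoms C8a (bearing O1) and C4a (bearing the C4 carbonyl). The rest of ring C, O1–C2–C3–C4(=O), is the skeleton of a 4-aryl-β-lactone with C2 as its only stereocentre.
- Key disconnection O1–C8a plus C4–C4a: the ring-A aryne from silyl triflate 12 is inserted into the acyl–oxygen bond of (S)-lactone 24. Ring C is the only ring made (rings A and B are bought as arenes); one acidic global deprotection follows.
- 12: phloroglucinol → bis-MOM phenol → tertiary allyl ether and Claisen rearrangement (C8 prenyl) → carbamate-directed ortho-silylation → one-pot decarbamoylation and triflation.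
- 24: 4-hydroxy-2-methoxybenzaldehyde → prenyl ether and Claisen rearrangement (C5' 1,1-dimethylallyl) → acetate → BINOL–Ti(OiPr)4 thioacetate Mukaiyama aldol (sets C2) → silver-assisted hydrolysis → carboxyl-activated lactonisation with retention.

Key step: step 15

Assumption: (S)-BINOL/Ti(OiPr)4 is taken to give the (S)-carbinol in step 12, as it does with benzaldehyde (to be confirmed by Mosher esters, otherwise (R)-BINOL is used); 4-hydroxy-2-methoxybenzaldehyde, S-tert-butyl thioacetate and 3-chloro-3-methylbut-1-yne are treated as commercial.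

**Ring A: aryne precursor**

Step 1
Reactants: 1 phloroglucinol
Product: 2 3,5-bis(methoxymethoxy)phenol
Conditions: MOMCl (2.0 equiv), i-Pr2NEt, CH2Cl2–DMF, 0 °C → rt; chromatography
Reagents that add atoms: chloromethyl methyl ether, COCCl
Why: Williamson-type O-alkylation of the symmetrical triphenol with two equivalents of MOMCl is statistical, and the bis-ether should be separable from the mono- and tris-ethers, which can be recycled.

Step 2
Reactants: 2 3,5-bis(methoxymethoxy)phenol
Product: 3 1,3-bis(methoxymethoxy)-5-[(2-methylbut-3-yn-2-yl)oxy]benzene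
Conditions: 3-chloro-3-methylbut-1-yne, DBU, CuCl2·2H2O (cat.), MeCN, 0 °C
Reagents that add atoms: 3-chloro-3-methylbut-1-yne, C#CC(C)(C)Cl
Why: copper-catalysed propargylic substitution of a phenol by a tertiary propargyl chloride is the standard route to aryl 1,1-dimethylpropargyl ethers and uses the only free hydroxyl.

Step 3
Reactants: 3 1,3-bis(methoxymethoxy)-5-[(2-methylbut-3-yn-2-yl)oxy]benzene
Product: 4 1,3-bis(methoxymethoxy)-5-[(2-methylbut-3-en-2-yl)oxy]benzene
Conditions: H2 (1 atm), Pd/CaCO3–Pb(OAc)2 (Lindlar), quinoline, EtOAc, rt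
Reagents that add atoms: none
Why: Lindlar semihydrogenation of the terminal alkyne should stop at the alkene, and nothing else in the molecule is reducible.

Step 4
Reactants: 4 1,3-bis(methoxymethoxy)-5-[(2-methylbut-3-en-2-yl)oxy]benzene
Product: 5 3,5-bis(methoxymethoxy)-2-(3-methylbut-2-en-1-yl)phenol
Conditions: toluene, 115 °C, sealed tube
Reagents that add atoms: none
Why: the aromatic Claisen rearrangement of the tertiary allyl aryl ether delivers the allyl terminus to an ortho carbon as a prenyl group, and because the two ortho positions are equivalent and rearomatisation is fast only this phenol can form.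

Step 5
Reactants: 5 3,5-bis(methoxymethoxy)-2-(3-methylbut-2-en-1-yl)phenol
Product: 6 3,5-bis(methoxymethoxy)-2-(3-methylbut-2-en-1-yl)phenyl N-(propan-2-yl)carbamate
Conditions: i-PrNCO, Et3N (cat.), CH2Cl2, rt
Reagents that add atoms: isopropyl isocyanate, CC(C)N=C=O
Why: base-catalysed addition of the phenol to the isocyanate gives the secondary O-aryl carbamate, which serves as the directing group and is later removed under mild base.

Step 6
Reactants: 6 3,5-bis(methoxymethoxy)-2-(3-methylbut-2-en-1-yl)phenyl N-(propan-2-yl)carbamate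
Product: 10 3,5-bis(methoxymethoxy)-2-(3-methylbut-2-en-1-yl)-6-(trimethylsilyl)phenyl N-(propan-2-yl)carbamate, via N-silyl carbamate 7 (not isolated), via aryllithium 8 (not isolated), via N-silyl C-silyl carbamate 9 (not isolated)
Conditions: TBSOTf (1.05 equiv), TMEDA, Et2O, 0 °C → rt; n-BuLi, TMEDA, −78 °C; TMSCl, −78 °C → rt; cold aq. NaHSO4 (brief), then NaHCO3
Reagents that add atoms: chlorotrimethylsilane, C[Si](C)(C)Cl; tert-butyldimethylsilyl triflate, CC(C)(C)[Si](C)(C)OS(=O)(=O)C(F)(F)F (its silyl group is present in 7–9 only)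
Why: directed ortho-metalation of the carbamate, N-silylated in the flask, should occur at C6, the only ring position flanked by the carbamate and a MOM ether and therefore more acidic than C4–H or the benzylic CH2 of the prenyl group, and quench with the silyl chloride followed by hydrolytic loss of the N-silyl group gives the ortho-silyl carbamate.

Step 7
Reactants: 10 3,5-bis(methoxymethoxy)-2-(3-methylbut-2-en-1-yl)-6-(trimethylsilyl)phenyl N-(propan-2-yl)carbamate
Product: 12 3,5-bis(methoxymethoxy)-6-(3-methylbut-2-en-1-yl)-2-(trimethylsilyl)phenyl trifluoromethanesulfonate, via silylphenol 11 (not isolated)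
Conditions: Et2NH, DBU, MeCN, 40 °C; then PhNTf2, rt → 40 °C
Reagents that add atoms: N-phenylbis(trifluoromethanesulfonimide), O=S(=O)(N(c1ccccc1)S(=O)(=O)C(F)(F)F)C(F)(F)F
Why: E1cB loss of isopropyl isocyanate from the deprotonated carbamate (trapped by diethylamine as the urea) frees the ortho-silyl phenoxide, which is triflated in the same flask so that the aryl–silicon bond and the MOM ethers never meet acid.

**Ring B: (S)-β-lactone**

Step 8
Reactants: 13 4-hydroxy-2-methoxybenzaldehyde
Product: 14 2-methoxy-4-[(3-methylbut-2-en-1-yl)oxy]benzaldehyde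
Conditions: prenyl bromide, K2CO3, acetone, reflux
Reagents that add atoms: prenyl bromide (1-bromo-3-methylbut-2-ene), CC(C)=CCBr
Why: Williamson etherification of the only phenol with a primary allylic bromide is unambiguous.

Step 9
Reactants: 14 2-methoxy-4-[(3-methylbut-2-en-1-yl)oxy]benzaldehyde
Product: 15 4-hydroxy-2-methoxy-5-(2-methylbut-3-en-2-yl)benzaldehyde
Conditions: EtOH–H2O (4:1), 130 °C, sealed tube
Reagents that add atoms: none
Why: the water-accelerated aromatic Claisen rearrangement transfers the allyl unit with allylic inversion to give the 1,1-dimethylallyl group at C5, the ortho position para to the methoxy group, because the other ortho carbon C3 lies between two oxygen substituents and cannot readily take a quaternary substituent.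

Step 10
Reactants: 15 4-hydroxy-2-methoxy-5-(2-methylbut-3-en-2-yl)benzaldehyde
Product: 16 4-formyl-5-methoxy-2-(2-methylbut-3-en-2-yl)phenyl acetate
Conditions: Ac2O, pyridine, DMAP (cat.), CH2Cl2, 0 °C → rt
Reagents that add atoms: acetic anhydride, CC(=O)OC(C)=O
Why: nucleophile-catalysed acylation gives the aryl acetate, an electron-poor mask that tempers the donor strength of the para oxygen (needed for the stability of the benzylic lactone), survives the aldol and fluoride steps and falls off in the final acid methanolysis.

Step 11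
Reactants: 17 S-tert-butyl thioacetate
Product: 19 1-(tert-butylsulfanyl)-1-(trimethylsilyloxy)ethene, via lithium enolate 18 (not isolated)
Conditions: LiN(i-Pr)2, THF, −78 °C; TMSCl, −78 °C → rt; distillation
Reagents that add atoms: chlorotrimethylsilane, C[Si](C)(C)Cl
Why: kinetic deprotonation of the thioester and O-silylation of its lithium enolate is the standard preparation of this silyl ketene thioacetal.

Step 12
Reactants: 16 4-formyl-5-methoxy-2-(2-methylbut-3-en-2-yl)phenyl acetate; 19 1-(tert-butylsulfanyl)-1-(trimethylsilyloxy)ethene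
Product: 21 S-tert-butyl (3S)-3-[4-acetoxy-2-methoxy-5-(2-methylbut-3-en-2-yl)phenyl]-3-hydroxypropanethioate, via silyl ether 20 (not isolated)
Conditions: (S)-BINOL (20 mol%), Ti(OiPr)4 (20 mol%), 4 Å MS, Et2O, −20 °C; then 1 M aq. HCl–THF, 0 °C
Reagents that add atoms: none
Why: in this catalytic asymmetric Mukaiyama aldol (Keck conditions) the BINOL–titanium Lewis acid binds the aldehyde and shields one face, so that the silyl ketene thioacetal is expected to add to the face that gives the (S)-carbinol, the future C2.

Step 13
Reactants: 21 S-tert-butyl (3S)-3-[4-acetoxy-2-methoxy-5-(2-methylbut-3-en-2-yl)phenyl]-3-hydroxypropanethioate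
Product: 22 (3S)-3-[4-acetoxy-2-methoxy-5-(2-methylbut-3-en-2-yl)phenyl]-3-hydroxypropanoic acid
Conditions: AgO2CCF3 (1.5 equiv), 2,6-lutidine, THF–H2O (4:1), rt
Reagents that add atoms: water, O
Why: thiophilic silver activation lets the thioester hydrolyse at near-neutral pH, so the aryl acetate, which hydroxide or hydroperoxide would cleave, and the acid-sensitive benzylic alcohol are left alone.

Step 14
Reactants: 22 (3S)-3-[4-acetoxy-2-methoxy-5-(2-methylbut-3-en-2-yl)phenyl]-3-hydroxypropanoic acid
Product: 24 (4S)-4-[4-acetoxy-2-methoxy-5-(2-methylbut-3-en-2-yl)phenyl]oxetan-2-one, via mixed anhydride 23 (not isolated)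
Conditions: PhSO2Cl (2 equiv), pyridine, 0 → 4 °C; cold neutral work-up, used promptly
Reagents that add atoms: benzenesulfonyl chloride, O=S(=O)(Cl)c1ccccc1 (its sulfonyl group is present in 23 only)
Why: in this carboxyl-activated lactonisation (Adam conditions) the carboxylate is sulfonylated to a mixed anhydride and the β-hydroxyl closes on the acyl carbon, so the C–O bond at the stereocentre is never broken and the (S) configuration is retained.

**Key step and endgame**

Step 15
Reactants: 12 3,5-bis(methoxymethoxy)-6-(3-methylbut-2-en-1-yl)-2-(trimethylsilyl)phenyl trifluoromethanesulfonate; 24 (4S)-4-[4-acetoxy-2-methoxy-5-(2-methylbut-3-en-2-yl)phenyl]oxetan-2-one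
Product: 27 (2S)-4'-acetoxy-2'-methoxy-5,7-bis(methoxymethoxy)-8-(3-methylbut-2-en-1-yl)-5'-(2-methylbut-3-en-2-yl)flavanone, via aryne 25 (not isolated), via oxonium zwitterion 26 (not isolated)
Conditions: CsF (3 equiv), MeCN–toluene (1:3), rt; 12 (1.5 equiv) added over several hours to 24
Reagents that add atoms: none
Why: Proposed new method: fluoride unmasks aryne 25 from 12, the ether-like ring oxygen of the strained lactone (ester resonance is weak in the four-membered ring) adds to C8a to give oxonium aryl anion 26, and the anion at C4a attacks the adjacent, strongly activated acyl carbon through a four-membered transition state, whereupon the acyl–oxygen bond breaks and the oxetanone expands to the chromanone. The closest known reactions are aryne insertion into the acyl–oxygen bond of carboxylic acids, which gives ortho-hydroxyaryl ketones by the same O-arylation and 1,3-acyl shift as in an anionic Fries rearrangement, and aryne insertion into the N–C(O) bond of β-lactams; insertion into a lactone acyl–oxygen bond has not been described. Ring C closes by intermolecular O-arylation followed by intramolecular C-acylation, a two-atom ring expansion of the lactone driven by release of its ring strain. No stereocentre is created: C2 comes from 24, and because neither C2–O1 nor C2–C3 is broken its (S) configuration is carried through. Two selectivities are needed: oxygen must add to C8a and not C4a, which the inductively withdrawing C5 OMOM group secures by distorting the aryne and stabilising negative charge at C4a (the C8 prenyl group is only a steric counter-bias), and the ring oxygen, not the carbonyl oxygen, must be the nucleophile, which the weak ester resonance of the β-lactone favours. The 4'-acetate keeps ring B poor enough that the benzylic C2–O bond of 24 and 26 does not ionise before acyl transfer, and slow release of the aryne in a weakly polar medium limits ene reaction with the prenyl group and base-induced opening of the product.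

Step 16
Reactants: 27 (2S)-4'-acetoxy-2'-methoxy-5,7-bis(methoxymethoxy)-8-(3-methylbut-2-en-1-yl)-5'-(2-methylbut-3-en-2-yl)flavanone
Product: 28 (2S)-5,7,4'-trihydroxy-2'-methoxy-8-(3-methylbut-2-en-1-yl)-5'-(2-methylbut-3-en-2-yl)flavanone (CNP0308136.1)
Conditions: HCl (1.25 M in MeOH), THF, 0 °C → rt
Reagents that add atoms: none
Why: acid-catalysed acetal solvolysis of both MOM ethers and acid-catalysed transesterification of the aryl acetate run under the same methanolic HCl, which avoids the base-induced retro-oxa-Michael opening that would racemise C2 and is mild enough to leave both prenyl-type alkenes unprotonated.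

**Compound list**
1 | phloroglucinol | Oc1cc(O)cc(O)c1 | starting material
2 | 3,5-bis(methoxymethoxy)phenol | COCOc1cc(O)cc(OCOC)c1 | intermediate
3 | 1,3-bis(methoxymethoxy)-5-[(2-methylbut-3-yn-2-yl)oxy]benzene | C#CC(C)(C)Oc1cc(OCOC)cc(OCOC)c1 | intermediate
4 | 1,3-bis(methoxymethoxy)-5-[(2-methylbut-3-en-2-yl)oxy]benzene | C=CC(C)(C)Oc1cc(OCOC)cc(OCOC)c1 | intermediate
5 | 3,5-bis(methoxymethoxy)-2-(3-methylbut-2-en-1-yl)phenol | CC(C)=CCc1c(O)cc(OCOC)cc1OCOC | intermediate
6 | 3,5-bis(methoxymethoxy)-2-(3-methylbut-2-en-1-yl)phenyl N-(propan-2-yl)carbamate | CC(C)NC(=O)Oc1cc(OCOC)cc(OCOC)c1CC=C(C)C | intermediate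
7 | N-(tert-butyldimethylsilyl) derivative of carbamate 6 | CC(C)N([Si](C)(C)C(C)(C)C)C(=O)Oc1cc(OCOC)cc(OCOC)c1CC=C(C)C | intermediate
8 | 6-lithio derivative of N-silyl carbamate 7 | CC(C)N([Si](C)(C)C(C)(C)C)C(=O)Oc1c([Li])c(OCOC)cc(OCOC)c1CC=C(C)C | intermediate
9 | N-(tert-butyldimethylsilyl)-6-(trimethylsilyl) carbamate | CC(C)N([Si](C)(C)C(C)(C)C)C(=O)Oc1c([Si](C)(C)C)c(OCOC)cc(OCOC)c1CC=C(C)C | intermediate
10 | 3,5-bis(methoxymethoxy)-2-(3-methylbut-2-en-1-yl)-6-(trimethylsilyl)phenyl N-(propan-2-yl)carbamate | CC(C)NC(=O)Oc1c([Si](C)(C)C)c(OCOC)cc(OCOC)c1CC=C(C)C | intermediate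
11 | 3,5-bis(methoxymethoxy)-2-(3-methylbut-2-en-1-yl)-6-(trimethylsilyl)phenol | C[Si](C)(C)c1c(O)c(CC=C(C)C)c(OCOC)cc1OCOC | intermediate
12 | 3,5-bis(methoxymethoxy)-6-(3-methylbut-2-en-1-yl)-2-(trimethylsilyl)phenyl trifluoromethanesulfonate | C[Si](C)(C)c1c(OCOC)cc(OCOC)c(CC=C(C)C)c1OS(=O)(=O)C(F)(F)F | intermediate
13 | 4-hydroxy-2-methoxybenzaldehyde | COc1cc(O)ccc1C=O | starting material
14 | 2-methoxy-4-[(3-methylbut-2-en-1-yl)oxy]benzaldehyde | COc1cc(OCC=C(C)C)ccc1C=O | intermediate
15 | 4-hydroxy-2-methoxy-5-(2-methylbut-3-en-2-yl)benzaldehyde | C=CC(C)(C)c1cc(C=O)c(OC)cc1O | intermediate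
16 | 4-formyl-5-methoxy-2-(2-methylbut-3-en-2-yl)phenyl acetate | C=CC(C)(C)c1cc(C=O)c(OC)cc1OC(C)=O | intermediate
17 | S-tert-butyl thioacetate | CC(=O)SC(C)(C)C | starting material
18 | lithium 1-(tert-butylsulfanyl)ethen-1-olate | [Li]OC(=C)SC(C)(C)C | intermediate
19 | 1-(tert-butylsulfanyl)-1-(trimethylsilyloxy)ethene | C=C(O[Si](C)(C)C)SC(C)(C)C | intermediate
20 | S-tert-butyl (3S)-3-[4-acetoxy-2-methoxy-5-(2-methylbut-3-en-2-yl)phenyl]-3-(trimethylsilyloxy)propanethioate | C=CC(C)(C)c1cc([C@@H](O[Si](C)(C)C)CC(=O)SC(C)(C)C)c(OC)cc1OC(C)=O | intermediate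
21 | S-tert-butyl (3S)-3-[4-acetoxy-2-methoxy-5-(2-methylbut-3-en-2-yl)phenyl]-3-hydroxypropanethioate | C=CC(C)(C)c1cc([C@@H](O)CC(=O)SC(C)(C)C)c(OC)cc1OC(C)=O | intermediate
22 | (3S)-3-[4-acetoxy-2-methoxy-5-(2-methylbut-3-en-2-yl)phenyl]-3-hydroxypropanoic acid | C=CC(C)(C)c1cc([C@@H](O)CC(=O)O)c(OC)cc1OC(C)=O | intermediate
23 | benzenesulfonic (3S)-3-[4-acetoxy-2-methoxy-5-(2-methylbut-3-en-2-yl)phenyl]-3-hydroxypropanoic anhydride | C=CC(C)(C)c1cc([C@@H](O)CC(=O)OS(=O)(=O)c2ccccc2)c(OC)cc1OC(C)=O | intermediate
24 | (4S)-4-[4-acetoxy-2-methoxy-5-(2-methylbut-3-en-2-yl)phenyl]oxetan-2-one | C=CC(C)(C)c1cc([C@@H]2CC(=O)O2)c(OC)cc1OC(C)=O | intermediate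
25 | 3,5-bis(methoxymethoxy)-6-(3-methylbut-2-en-1-yl)benzyne (1,2-didehydrobenzene) | COCOC1=CC(OCOC)=C(CC=C(C)C)C#C1 | intermediate
26 | O-aryl oxetanonium aryl anion zwitterion (ring oxygen of 24 bonded to C8a, carbanion at C4a) | C=CC(C)(C)c1cc([C@@H]2CC(=O)[O+]2c3[c-]c(OCOC)cc(OCOC)c3CC=C(C)C)c(OC)cc1OC(C)=O | intermediate
27 | (2S)-4'-acetoxy-2'-methoxy-5,7-bis(methoxymethoxy)-8-(3-methylbut-2-en-1-yl)-5'-(2-methylbut-3-en-2-yl)flavanone | C=CC(C)(C)c1cc([C@@H]2CC(=O)c3c(OCOC)cc(OCOC)c(CC=C(C)C)c3O2)c(OC)cc1OC(C)=O | intermediate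
28 | (2S)-5,7,4'-trihydroxy-2'-methoxy-8-(3-methylbut-2-en-1-yl)-5'-(2-methylbut-3-en-2-yl)flavanone (CNP0308136.1) | C=CC(C)(C)c1cc([C@@H]2CC(=O)c3c(O)cc(O)c(CC=C(C)C)c3O2)c(OC)cc1O | target

**Step count**
Total: 16 steps. Longest linear sequence: 9 steps (steps 1–7, 15, 16, from phloroglucinol); the ring-B branch is 8 steps (steps 8–10, 12–16), and step 11 makes a reagent.

**Steps most likely to fail**

1. Step 15 (proposed new method). Several processes can defeat it.
 - The lactone is a weak nucleophile, so the aryne may instead be consumed by ene reaction with prenyl groups or by fluoride-derived nucleophiles.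
 - Attack through the carbonyl oxygen, not the ring oxygen, would lead through a spiro benzoxete and ionisation at C2 to racemic or rearranged material.
 - The benzylic lactone may ionise and lose CO2.
 - The product may open by base-induced retro-oxa-Michael reaction, with erosion of configuration at C2.
 - The enantiomeric purity of 27 is the probe for the last three.

 Fallback by known chemistry, setting out from 16 and 12 and returning at 27: Knoevenagel–Doebner condensation of 16 with malonic acid (pyridine, cat. piperidine, 80 °C; any phenol freed is re-acetylated with Ac2O) should give (E)-3-[4-acetoxy-2-methoxy-5-(2-methylbut-3-en-2-yl)phenyl]prop-2-enoic acid F1. The established insertion of an aryne into the O–C(acyl) bond of a carboxylic acid (12, CsF, THF, 125 °C, sealed tube) places oxygen on C8a and the cinnamoyl group on C4a under the same regiocontrol and should give the 2'-hydroxychalcone F2. This closes by oxa-Michael addition under the same conditions (or with NaOAc in EtOH) to the racemic flavanone F3. Kinetic resolution by asymmetric transfer hydrogenation (RuCl[(R,R)-TsDPEN](p-cymene), HCO2H–Et3N, rt, to about half conversion) should reduce the (2R)-enantiomer to the cis-(2R,4R)-flavan-4-ol F4 and leave (2S)-27, which re-enters at step 16.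

2. Step 14. The benzylic hydroxyl may be sulfonylated in place of the carboxylate, or the electron-rich benzylic C–O bond may ionise. Either leads to decarboxylative elimination to the styrene or to erosion of enantiomeric purity. The lactone may also be lost on silica.

 Fallback, setting out from 16 and returning at 24: a catalytic asymmetric acyl halide–aldehyde cyclocondensation (acetyl chloride, i-Pr2NEt, O-trimethylsilylquinine or its quinidine pseudoenantiomer as catalyst, whichever delivers the (S)-lactone, LiClO4, CH2Cl2–Et2O, −78 °C). Ketene is generated in the flask and adds [2+2] to the aldehyde under alkaloid control, so the ring is built cold and without acid or sulfonate salts, and steps 11–14 are bypassed. This fallback makes no new compound (F0).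

3. Step 9. The allyl unit may migrate to C3 in place of C5, the prenyl ether may simply cleave, or the ortho-(1,1-dimethylallyl)phenol may cyclise to a dihydrobenzofuran at the temperature needed.

 Fallback, setting out from 13 and returning at 15: bromination (NBS, MeCN, 0 °C) at the position ortho to the hydroxyl and para to the methoxy group should give 5-bromo-4-hydroxy-2-methoxybenzaldehyde F5. A palladium-catalysed γ-selective Suzuki–Miyaura coupling with prenylboronic acid pinacol ester (Pd(OAc)2, bulky biaryl di-tert-butylphosphine, K3PO4, aq. THF; ligand-controlled coupling at the tertiary allyl terminus, known for 3,3-disubstituted allylboronates) then forms the aryl–C(CH3)2CH=CH2 bond directly and gives 15, which continues at step 10.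

**Further compounds**
F1 | step 15 | (E)-3-[4-acetoxy-2-methoxy-5-(2-methylbut-3-en-2-yl)phenyl]prop-2-enoic acid | C=CC(C)(C)c1cc(/C=C/C(=O)O)c(OC)cc1OC(C)=O
F2 | step 15 | (E)-3-[4-acetoxy-2-methoxy-5-(2-methylbut-3-en-2-yl)phenyl]-1-[2-hydroxy-4,6-bis(methoxymethoxy)-3-(3-methylbut-2-en-1-yl)phenyl]prop-2-en-1-one | C=CC(C)(C)c1cc(/C=C/C(=O)c2c(OCOC)cc(OCOC)c(CC=C(C)C)c2O)c(OC)cc1OC(C)=O
F3 | step 15 | racemic 4'-acetoxy-2'-methoxy-5,7-bis(methoxymethoxy)-8-(3-methylbut-2-en-1-yl)-5'-(2-methylbut-3-en-2-yl)flavanone | C=CC(C)(C)c1cc(C2CC(=O)c3c(OCOC)cc(OCOC)c(CC=C(C)C)c3O2)c(OC)cc1OC(C)=O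
F4 | step 15 | (2R,4R)-4'-acetoxy-2'-methoxy-5,7-bis(methoxymethoxy)-8-(3-methylbut-2-en-1-yl)-5'-(2-methylbut-3-en-2-yl)flavan-4-ol | C=CC(C)(C)c1cc([C@H]2C[C@@H](O)c3c(OCOC)cc(OCOC)c(CC=C(C)C)c3O2)c(OC)cc1OC(C)=O
F0 | step 14 | none | none
F5 | step 9 | 5-bromo-4-hydroxy-2-methoxybenzaldehyde | COc1cc(O)c(Br)cc1C=O
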